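**Retrosynthetic overview**
1. Target 21 ⇒ C20=C21 alkene plus enol ester: aldehyde 12 + 5-phosphonotetronic acid 17 + hexadecanoyl chloride 18 (new (E)-selective olefination, acylation in the same flask).
2. 12 ⇒ alcohol 11 ⇒ C16–C17 bond by visible-light iridium/nickel decarboxylative sp3–sp3 coupling of acid 9 with (R)-3-bromo-2-methylpropan-1-ol 10, which supplies the only stereocentre.
3. 9 ⇒ allylic bromide 8 + acetic acid dianion; 8 ⇒ 8-hydroxygeranyl acetate 2 + 3-furylmethyl Grignard 6 (both (E)-alkenes are bought in geranyl acetate 1).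
4. 17 ⇒ 3-methyltetronic acid 13 by C-5 bromination and P–C bond formation.
5. Rings: none is built. The furan comes from furan-3-ylmethanol 3 (joined in step 3) and the butenolide from 13 (joined in step 10).

Assumption: the target is taken exactly as drawn, (18S,20E), with the side chain on the exocyclic alkene syn to the acyloxy-bearing ring carbon; 10 and 13 are bought.

**Step 1**
Reactants: 1 geranyl acetate
Product: 2 (2E,6E)-8-hydroxy-3,7-dimethylocta-2,6-dien-1-yl acetate
Conditions: SeO2 (10 mol %), t-BuOOH (3 equiv), salicylic acid (10 mol %), CH2Cl2, rt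
Reagents that add atoms: tert-butyl hydroperoxide, CC(C)(C)OO (source of the new oxygen, relayed by catalytic SeO2, O=[Se]=O)
Why: Sharpless SeO2/t-BuOOH allylic oxidation (ene reaction, then [2,3]-sigmatropic shift) hydroxylates only the (E)-methyl group of the more electron-rich terminal alkene, so both (E)-trisubstituted alkenes of the target are bought and kept.

**Step 2**
Reactants: 3 furan-3-ylmethanol
Product: 5 3-(chloromethyl)furan, via furan-3-ylmethyl methanesulfonate 4 (not isolated)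
Conditions: MsCl, Et3N, CH2Cl2, −20 °C; then LiCl, DMF, 0 °C
Reagents that add atoms: lithium chloride, [Li+].[Cl-]
Why: Collington–Meyers chlorination (mesylation, then SN2 displacement by chloride) works under non-acidic conditions, so the sensitive furylmethyl chloride forms without harm to the furan; 5 is used at once.

**Step 3**
Reactants: 2 (2E,6E)-8-hydroxy-3,7-dimethylocta-2,6-dien-1-yl acetate; 5 3-(chloromethyl)furan
Product: 7 (2E,6E)-9-(furan-3-yl)-2,6-dimethylnona-2,6-dien-1-ol, via (furan-3-ylmethyl)magnesium chloride 6 (not isolated)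
Conditions: 5, Mg, THF, 0 °C to rt (2.3 equiv of 6); then 2, Li2CuCl4 (3 mol %), THF, −78 to 0 °C; aq. NH4Cl
Reagents that add atoms: none
Why: Li2CuCl4-catalysed Grignard–allylic acetate cross-coupling (Fouquet–Schlosser type, as in the classical dendrolasin synthesis): one equivalent of 6 deprotonates the hydroxyl, then substitution occurs at the primary allylic carbon with retention of the (E)-alkene.

**Step 4**
Reactants: 7 (2E,6E)-9-(furan-3-yl)-2,6-dimethylnona-2,6-dien-1-ol
Product: 8 3-[(3E,7E)-9-bromo-4,8-dimethylnona-3,7-dien-1-yl]furan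
Conditions: CBr4, PPh3, CH2Cl2, −20 to 0 °C
Reagents that add atoms: carbon tetrabromide, BrC(Br)(Br)Br
Why: Appel bromination of the primary allylic alcohol is neutral and cold, so there is no allylic transposition and the furan survives.

**Step 5**
Reactants: 8 3-[(3E,7E)-9-bromo-4,8-dimethylnona-3,7-dien-1-yl]furan
Product: 9 (4E,8E)-11-(furan-3-yl)-4,8-dimethylundeca-4,8-dienoic acid
Conditions: AcOH, LiN(iPr)2 (2 equiv per AcOH), THF–DMPU, 0 to 35 °C; then 8, 0 °C to rt; cold 1 M HCl to pH 3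
Reagents that add atoms: acetic acid, CC(=O)O (used as its dilithium dianion)
Why: C-alkylation of the acetic acid dianion (SN2 at the primary allylic bromide) adds C16 and the carboxyl carbon in one step and gives the free acid directly.

**Step 6**
Reactants: 9 (4E,8E)-11-(furan-3-yl)-4,8-dimethylundeca-4,8-dienoic acid; 10 (R)-3-bromo-2-methylpropan-1-ol
Product: 11 (2S,6E,10E)-13-(furan-3-yl)-2,6,10-trimethyltrideca-6,10-dien-1-ol
Conditions: 10 (2 equiv), [Ir{dF(CF3)ppy}2(dtbbpy)]PF6 (2 mol %), NiCl2(dme) (10 mol %), 4,4'-dimethoxy-2,2'-bipyridine (10 mol %), K2CO3, H2O (20 equiv), MeCN, blue LEDs (450 nm), 25 °C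
Reagents that add atoms: none
Why: Iridium/nickel metallaphotoredox decarboxylative C(sp3)–C(sp3) cross-coupling: the excited photocatalyst oxidises the carboxylate of 9, loss of CO2 gives the primary C16 radical, this is captured by the alkylnickel formed from 10 and zerovalent nickel, and reductive elimination forms C16–C17; the stereocentre bought in 10 is β to the reacting carbon and is carried through untouched.

**Step 7**
Reactants: 11 (2S,6E,10E)-13-(furan-3-yl)-2,6,10-trimethyltrideca-6,10-dien-1-ol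
Product: 12 (2S,6E,10E)-13-(furan-3-yl)-2,6,10-trimethyltrideca-6,10-dienal
Conditions: Dess–Martin periodinane, CH2Cl2, 0 °C to rt
Reagents that add atoms: none
Why: Dess–Martin oxidation is neutral and non-enolising, so the α-methyl aldehyde forms without epimerisation; it is used directly in step 10.

**Step 8**
Reactants: 13 3-methyltetronic acid (4-hydroxy-3-methylfuran-2(5H)-one)
Product: 15 5-bromo-4-[(tert-butyldimethylsilyl)oxy]-3-methylfuran-2(5H)-one, via 2,4-bis[(tert-butyldimethylsilyl)oxy]-3-methylfuran 14 (not isolated)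
Conditions: TBSOTf (2.2 equiv), Et3N, CH2Cl2, 0 °C; then NBS, −78 °C
Reagents that add atoms: tert-butyldimethylsilyl trifluoromethanesulfonate, CC(C)(C)[Si](C)(C)OS(=O)(=O)C(F)(F)F; N-bromosuccinimide, O=C1CCC(=O)N1Br
Why: Double silylation gives the 2,4-bis(silyloxy)furan (a cyclic 1,3-bis-silyl enol ether), whose terminal C-5 is brominated by NBS as in the known γ-halogenation of 2-silyloxyfurans; C-3 is blocked by the methyl group.

**Step 9**
Reactants: 15 5-bromo-4-[(tert-butyldimethylsilyl)oxy]-3-methylfuran-2(5H)-one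
Product: 17 diphenyl (3-hydroxy-4-methyl-5-oxo-2,5-dihydrofuran-2-yl)phosphonate, via its 3-O-tert-butyldimethylsilyl ether 16 (not isolated)
Conditions: (PhO)2P(O)H, i-Pr2NEt, CH2Cl2, 0 °C to rt; then 1 M HCl, THF, 0 °C
Reagents that add atoms: diphenyl phosphite, O=[PH](Oc1ccccc1)Oc1ccccc1
Why: Michaelis–Becker P-alkylation of diphenyl phosphite by the activated 5-bromobutenolide (the way Ando-type diaryl phosphonates are made from α-bromo esters); the labile silyl enol ether is hydrolysed on acidic work-up.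

**Step 10**
Reactants: 12 (2S,6E,10E)-13-(furan-3-yl)-2,6,10-trimethyltrideca-6,10-dienal; 17 diphenyl (3-hydroxy-4-methyl-5-oxo-2,5-dihydrofuran-2-yl)phosphonate; 18 hexadecanoyl chloride
Product: 21 (2E)-2-[(2S,6E,10E)-13-(furan-3-yl)-2,6,10-trimethyltrideca-6,10-dien-1-ylidene]-4-methyl-5-oxo-2,5-dihydrofuran-3-yl hexadecanoate, via dipotassium dianion of the phosphonate 19 (not isolated), via potassium (18S,20E)-variabilinate 20 (not isolated)
Conditions: 17 (1.1 equiv), KN(SiMe3)2 (2.2 equiv), 18-crown-6, THF, −78 °C; 12, −78 to −40 °C; then 18 (1.5 equiv), −40 to 0 °C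
Reagents that add atoms: none
Why: Proposed new method: an Ando-type Horner–Wadsworth–Emmons olefination run from the dianion of a 5-(diaryloxyphosphoryl)tetronic acid, where the electron-poor diphenoxyphosphoryl group makes addition to 12 irreversible and elimination fast, so the kinetic adduct that places the aldehyde substituent syn to the carbanion-stabilising C-4 (the counterpart of the ester in a (Z)-selective Ando or Still–Gennari olefination) collapses by syn-elimination to the contra-thermodynamic (20E)-ylidene; the 4-oxide is small, cannot migrate to the aldolate as an acyl or silyl group would, and is acylated in the same flask by 18; the closest known reactions are the Ando and Still–Gennari olefinations and the (Z)-selective HWE of 5-(dialkoxyphosphoryl)butenolides; the C-18 stereocentre comes unchanged from 10.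

**Compound list**
1 | geranyl acetate, (2E)-3,7-dimethylocta-2,6-dien-1-yl acetate | CC(C)=CCC/C(C)=C/COC(C)=O | starting material
2 | (2E,6E)-8-hydroxy-3,7-dimethylocta-2,6-dien-1-yl acetate | OC/C(C)=C/CC/C(C)=C/COC(C)=O | intermediate
3 | furan-3-ylmethanol | OCc1ccoc1 | starting material
4 | furan-3-ylmethyl methanesulfonate | CS(=O)(=O)OCc1ccoc1 | intermediate (not isolated)
5 | 3-(chloromethyl)furan | ClCc1ccoc1 | intermediate
6 | (furan-3-ylmethyl)magnesium chloride | Cl[Mg]Cc1ccoc1 | intermediate (not isolated)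
7 | (2E,6E)-9-(furan-3-yl)-2,6-dimethylnona-2,6-dien-1-ol | OC/C(C)=C/CC/C(C)=C/CCc1ccoc1 | intermediate
8 | 3-[(3E,7E)-9-bromo-4,8-dimethylnona-3,7-dien-1-yl]furan | BrC/C(C)=C/CC/C(C)=C/CCc1ccoc1 | intermediate
9 | (4E,8E)-11-(furan-3-yl)-4,8-dimethylundeca-4,8-dienoic acid | OC(=O)CC/C(C)=C/CC/C(C)=C/CCc1ccoc1 | intermediate
10 | (R)-3-bromo-2-methylpropan-1-ol | OC[C@@H](C)CBr | starting material
11 | (2S,6E,10E)-13-(furan-3-yl)-2,6,10-trimethyltrideca-6,10-dien-1-ol | OC[C@@H](C)CCC/C(C)=C/CC/C(C)=C/CCc1ccoc1 | intermediate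
12 | (2S,6E,10E)-13-(furan-3-yl)-2,6,10-trimethyltrideca-6,10-dienal | O=C[C@@H](C)CCC/C(C)=C/CC/C(C)=C/CCc1ccoc1 | intermediate
13 | 3-methyltetronic acid, 4-hydroxy-3-methylfuran-2(5H)-one | CC1=C(O)COC1=O | starting material
14 | 2,4-bis[(tert-butyldimethylsilyl)oxy]-3-methylfuran | Cc1c(O[Si](C)(C)C(C)(C)C)coc1O[Si](C)(C)C(C)(C)C | intermediate (not isolated)
15 | 5-bromo-4-[(tert-butyldimethylsilyl)oxy]-3-methylfuran-2(5H)-one (racemic) | CC1=C(O[Si](C)(C)C(C)(C)C)C(Br)OC1=O | intermediate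
16 | diphenyl {3-[(tert-butyldimethylsilyl)oxy]-4-methyl-5-oxo-2,5-dihydrofuran-2-yl}phosphonate (racemic) | CC1=C(O[Si](C)(C)C(C)(C)C)C(OC1=O)P(=O)(Oc1ccccc1)Oc1ccccc1 | intermediate (not isolated)
17 | diphenyl (3-hydroxy-4-methyl-5-oxo-2,5-dihydrofuran-2-yl)phosphonate (racemic) | CC1=C(O)C(OC1=O)P(=O)(Oc1ccccc1)Oc1ccccc1 | intermediate
18 | hexadecanoyl chloride (palmitoyl chloride) | CCCCCCCCCCCCCCCC(=O)Cl | starting material
19 | dipotassium 2-(diphenoxyphosphoryl)-4-methyl-5-oxo-2,5-dihydrofuran-2-id-3-olate (dianion of 17) | CC1=C([O-])[C-](OC1=O)P(=O)(Oc1ccccc1)Oc1ccccc1.[K+].[K+] | intermediate (not isolated)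
20 | potassium (2E)-2-[(2S,6E,10E)-13-(furan-3-yl)-2,6,10-trimethyltrideca-6,10-dien-1-ylidene]-4-methyl-5-oxo-2,5-dihydrofuran-3-olate (potassium salt of (18S,20E)-variabilin) | [K+].[O-]C1=C(C)C(=O)O/C1=C/[C@@H](C)CCC/C(C)=C/CC/C(C)=C/CCc1ccoc1 | intermediate (not isolated)
21 | (2E)-2-[(2S,6E,10E)-13-(furan-3-yl)-2,6,10-trimethyltrideca-6,10-dien-1-ylidene]-4-methyl-5-oxo-2,5-dihydrofuran-3-yl hexadecanoate ((18S,20E)-variabilin O-palmitate, CNP0269639.1) | CCCCCCCCCCCCCCCC(=O)OC1=C(C)C(=O)O/C1=C/[C@@H](C)CCC/C(C)=C/CC/C(C)=C/CCc1ccoc1 | target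

**Step count and risks**
Total: 10 steps. Longest linear sequence: 7 steps (1, 3, 4, 5, 6, 7, 10, from geranyl acetate).

Most likely to fail, first: step 10 (the proposed new olefination). The E/Z ratio may be low, and the basic dianion 19 may enolise aldehyde 12. The fallback uses known chemistry, sets out from 12 and comes back at 21. The dilithium dianion of 13 (LiN(iPr)2, 2 equiv, THF, −78 °C) is added to 12 to give the aldol 4-hydroxy-5-[(2S,6E,10E)-13-(furan-3-yl)-1-hydroxy-2,6,10-trimethyltrideca-6,10-dien-1-yl]-3-methylfuran-2(5H)-one F1 as a diastereomer mixture. Hexadecanoyl chloride 18 (2.5 equiv) with Et3N gives the bis-ester (2S,6E,10E)-13-(furan-3-yl)-1-[3-(hexadecanoyloxy)-4-methyl-5-oxo-2,5-dihydrofuran-2-yl]-2,6,10-trimethyltrideca-6,10-dien-1-yl hexadecanoate F2. DBU in the same flask eliminates palmitate (E1cB) to the thermodynamic (20Z)-isomer, (2Z)-2-[(2S,6E,10E)-13-(furan-3-yl)-2,6,10-trimethyltrideca-6,10-dien-1-ylidene]-4-methyl-5-oxo-2,5-dihydrofuran-3-yl hexadecanoate F3. Sensitised irradiation of F3 (thioxanthen-9-one, 405 nm, degassed MeCN) gives a Z/E photostationary mixture; 21 is separated by preparative HPLC and F3 is recycled.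

Second: step 6 (the photochemical union). The unactivated primary acid may decarboxylate slowly, carboxylate and bromide may give some ester by SN2, and reversible 3-exo closure of the homoallylic C16 radical could erode the C12=C13 geometry. The fallback sets out from 9 and comes back at 12, keeping the carboxyl carbon of 9 as C17. LiAlH4 reduces 9 to (4E,8E)-11-(furan-3-yl)-4,8-dimethylundeca-4,8-dien-1-ol F4. CBr4/PPh3 gives 3-[(3E,7E)-11-bromo-4,8-dimethylundeca-3,7-dien-1-yl]furan F5, and Mg in THF gives [(4E,8E)-11-(furan-3-yl)-4,8-dimethylundeca-4,8-dien-1-yl]magnesium bromide F6. This is coupled (ZnCl2 5 mol %, THF, 0 °C; SN2 with inversion) with ethyl (2S)-2-{[(trifluoromethyl)sulfonyl]oxy}propanoate F7, made from ethyl (S)-lactate with Tf2O and 2,6-lutidine. The product is ethyl (2S,6E,10E)-13-(furan-3-yl)-2,6,10-trimethyltrideca-6,10-dienoate F8, whose stereocentre is the one bought in the lactate. i-Bu2AlH at −78 °C gives 12.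

Third: step 8. Bromination of 14 could go to C-3 instead of C-5, and 15 is moisture-sensitive. The fallback sets out from 13 and comes back at 17. Me2SO4/K2CO3 in acetone gives 4-methoxy-3-methylfuran-2(5H)-one F9. Wohl–Ziegler bromination (NBS, AIBN, PhCF3, 80 °C) gives 5-bromo-4-methoxy-3-methylfuran-2(5H)-one F10. (PhO)2P(O)H with i-Pr2NEt gives diphenyl (3-methoxy-4-methyl-5-oxo-2,5-dihydrofuran-2-yl)phosphonate F11. LiCl in DMF at 80 °C removes the methyl group, and acidification gives 17.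

**Further compounds**
F1 | step 10 | 4-hydroxy-5-[(2S,6E,10E)-13-(furan-3-yl)-1-hydroxy-2,6,10-trimethyltrideca-6,10-dien-1-yl]-3-methylfuran-2(5H)-one | CC1=C(O)C(OC1=O)C(O)[C@@H](C)CCC/C(C)=C/CC/C(C)=C/CCc1ccoc1
F2 | step 10 | (2S,6E,10E)-13-(furan-3-yl)-1-[3-(hexadecanoyloxy)-4-methyl-5-oxo-2,5-dihydrofuran-2-yl]-2,6,10-trimethyltrideca-6,10-dien-1-yl hexadecanoate | CCCCCCCCCCCCCCCC(=O)OC1=C(C)C(=O)OC1C(OC(=O)CCCCCCCCCCCCCCC)[C@@H](C)CCC/C(C)=C/CC/C(C)=C/CCc1ccoc1
F3 | step 10 | (2Z)-2-[(2S,6E,10E)-13-(furan-3-yl)-2,6,10-trimethyltrideca-6,10-dien-1-ylidene]-4-methyl-5-oxo-2,5-dihydrofuran-3-yl hexadecanoate | CCCCCCCCCCCCCCCC(=O)OC1=C(C)C(=O)O/C1=C\[C@@H](C)CCC/C(C)=C/CC/C(C)=C/CCc1ccoc1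
F4 | step 6 | (4E,8E)-11-(furan-3-yl)-4,8-dimethylundeca-4,8-dien-1-ol | OCCC/C(C)=C/CC/C(C)=C/CCc1ccoc1
F5 | step 6 | 3-[(3E,7E)-11-bromo-4,8-dimethylundeca-3,7-dien-1-yl]furan | BrCCC/C(C)=C/CC/C(C)=C/CCc1ccoc1
F6 | step 6 | [(4E,8E)-11-(furan-3-yl)-4,8-dimethylundeca-4,8-dien-1-yl]magnesium bromide | Br[Mg]CCC/C(C)=C/CC/C(C)=C/CCc1ccoc1
F7 | step 6 | ethyl (2S)-2-{[(trifluoromethyl)sulfonyl]oxy}propanoate | CCOC(=O)[C@H](C)OS(=O)(=O)C(F)(F)F
F8 | step 6 | ethyl (2S,6E,10E)-13-(furan-3-yl)-2,6,10-trimethyltrideca-6,10-dienoate | CCOC(=O)[C@@H](C)CCC/C(C)=C/CC/C(C)=C/CCc1ccoc1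
F9 | step 8 | 4-methoxy-3-methylfuran-2(5H)-one | COC1=C(C)C(=O)OC1
F10 | step 8 | 5-bromo-4-methoxy-3-methylfuran-2(5H)-one | COC1=C(C)C(=O)OC1Br
F11 | step 8 | diphenyl (3-methoxy-4-methyl-5-oxo-2,5-dihydrofuran-2-yl)phosphonate | COC1=C(C)C(=O)OC1P(=O)(Oc1ccccc1)Oc1ccccc1
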